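# Total synthesis proposal for 14-deoxy-11-hydroxyandrographolide (31)

Atoms carry the labdane numbers throughout: C1–C10 for the decalin, C11–C16 for the side chain and lactone, C17 for the methylene carbon on C8, C18 (equatorial) and C19 (axial) on C4, C20 for the methyl on C10. Compounds carry plain numbers 1–31.

## Analysis of the target

The target 31 is a trans-fused decalin (rings A and B) joined through the two-carbon bridge C11(OH)–C12H2 to the α-carbon C13 of a butenolide (C13=C14, C15H2–O, C16=O). Ring A carries an equatorial hydroxyl on C3 and a quaternary C4 with an equatorial methyl (C18) and an axial hydroxymethyl (C19). Ring B carries the exocyclic methylene C8=C17 and the equatorial side chain on C9. Five of the six stereocentres (C3, C4, C5, C10, C9) are contiguous on the decalin: O3 and C19 lie on the face of the angular methyl C20, C19 and C20 are 1,3-diaxial, and H5 and H9 are axial on the opposite face. The sixth stereocentre, the (R)-carbinol C11, lies outside the rings next to the hindered C9. Sensitive groups are the 1,1-disubstituted alkene C8=C17 (it moves into the ring under acid and forbids hydrogenation), the butenolide (base-labile, reducible, a Michael acceptor) and the three hydroxyls, which need differentiated protection. The hard points are the quaternary C4 with its oxygenated carbon in the more crowded axial position, an alkene that must end outside the ring, and C11. The strategy rests on one observation: equatorial O3, axial C19, trans C5/C10, equatorial C11 and C8=C17 together are what a chair–chair folded acyclic epoxy diene leaves behind when a C3–C4 epoxide is opened by the C5=C10 alkene and the cascade is ended at C9 by an allylsilane.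

## Retrosynthetic reasoning

**31 to 30.** The last operation only removes protecting groups. O3 and O19 are tied as an acetonide and O11 is a triethylsilyl ether, so that one mild acidic step frees all three hydroxyls without touching C8=C17 or the lactone.

**30 to 29 to 27 (C13–C16 and C16–O15).** The butenolide is cut at its acyl carbon. A (Z)-iodoalkene with iodine on C13 and the C15 hydroxyl cis to it (29) closes to the lactone by palladium-catalysed carbonylation, so the carbonyl carbon can only end on C13. Compound 29 comes from the propargylic alcohol 27 by hydroxyl-directed trans-hydroalumination and iodination, which fixes both the position of iodine and the alkene geometry.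

**27 to 26 to 25 to 24 (C14–C15 and C11–C12).** C15 is added to the terminal alkyne of 26 as a one-carbon electrophile. The bond C11–C12 is cut next: a propargyl nucleophile adds to the C11 aldehyde 24 and creates the C11 carbinol. The cut is made here because it puts the new stereocentre directly beside C9, whose substituents (quaternary C10, sp2 C8, H9) give a Felkin–Anh preference for the required (11R) alcohol 25.

**24 to 23 to 22 to 21 (protecting-group exchange).** The cyclisation is best run with a benzyl ether on O19 and an acetate on O11, but a benzyl ether cannot be removed once the butenolide and the exocyclic alkene are both present. It is therefore taken off directly after the cyclisation, together with the acetate, by dissolving-metal reduction (21 to 22). The acetonide 23 then leaves O11 as the only free hydroxyl for oxidation to 24.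

**21 to 20 (C4–C5 and C9–C10, the key disconnection).** Both rings are opened at once to the acyclic epoxy diene 20. A Lewis acid should open the C3–C4 epoxide at C4, and the C5=C10 alkene and the allylsilane C8=C9 should then close rings A and B. This gives, in one step, C4, C5, C10 and C9, the equatorial O3, the C8=C17 alkene in its only possible position, and C11 already oxygenated. Every ring stereocentre is relayed from the epoxide and the two alkene geometries of 20.

**20 to 19 to 18 to 16 to 15 (C8–C17).** The allylsilane is unmasked from the β-keto ester 15. Its (Z)-enol phosphate 16 is cross-coupled with the silylmethyl Grignard reagent 17 with retention, which puts C17 cis to C11 as the cyclisation requires. Reduction and acetylation of the ester 18 give 20.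

**15 to 13 + 14 (C6–C7).** The β-keto ester comes from γ-alkylation of the dianion of methyl acetoacetate 14 with the allylic bromide 13. This joins the two halves at an unfunctionalised sp3–sp3 bond and brings C7, C8, C9 and C11 in one step.

**13 to 11 to 10 to 9 to 8 (epoxide).** The bromide comes from the alcohol 11 by way of the mesylate 12. The epoxide is the Sharpless product 9 of the (Z)-allylic alcohol 8, benzylated to 10. The Sharpless reaction is chosen because it acts only on the alkene next to the free hydroxyl and leaves the C5=C10 alkene alone, and because the (Z)-geometry of 8 places the future C19 cis to the chain.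

**8 to 7 to 5 + 6, and 5 to 4 to 3 to 2 to 1.** The (Z)-trisubstituted allylic alcohol is made by Still–Gennari olefination of the aldehyde 5 with the phosphonate 6 and reduction of the enoate 7. The aldehyde is what remains of geraniol 1 after silylation (2), epoxidation of the distal alkene (3) and glycol cleavage by way of the diol 4.

## Alternatives that were turned down

**Alternative 1: silicon-tethered radical delivery of C19 from O3.**
- Disconnection: the C4–C19 bond. In the forward direction the (bromomethyl)dimethylsilyl ether A1 of a C3 allylic alcohol, with a C4=C5 alkene in a preformed bicycle, is treated with Bu3SnH and AIBN. The α-silyl radical adds 5-exo to C4, the C5 radical takes a hydrogen atom from the stannane, and the oxasilolane A2 results; oxidative cleavage of the C–Si bond would give the 3,19-diol.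
- For it: the tether forces C19 onto the face of O3, which is the relationship in 31, and a radical forms the crowded quaternary centre without any cationic rearrangement. On the certainty of the O3/C19 relationship it is at least as strong as the chosen route, because it does not depend on the purity of an alkene geometry.
- Against it: C5 is set by hydrogen-atom transfer to a tertiary ring-fusion radical, which has no strong bias for the trans fusion. C3 must be set earlier by a separate reduction. The step makes one skeletal bond and no ring of the carbon skeleton. In A2 ring B is bare: the methylene C17, the stereocentre C9, C11 and the whole side chain would all have to be built on a neopentyl C9 ketone, which costs many steps, and a stoichiometric tin hydride is needed.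
- Comparison: the chosen cyclisation makes both rings, C4, C5, C10 and C9, the C8=C17 alkene and an oxygenated C11 in one step from an acyclic precursor.

**Alternative 2: samarium Reformatsky closure of ring A at C3–C4.**
- Disconnection: the C3–C4 bond. In the forward direction SmI2 turns the tertiary α-bromo ester of A3 into a samarium enolate, which adds to the C3 aldehyde (6-exo-trig) and gives the β-hydroxy ester A4.
- For it: one mild, chemoselective step closes ring A and sets C3 and C4. C19 is distinguished from C18 by its oxidation state from the start. A samarium-bridged transition state places hydroxyl and ester cis, as in 31. On functional-group tolerance it is stronger than a Lewis-acid cascade.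
- Against it: the cis pair can be axial ester with equatorial hydroxyl (needed) or the reverse, and the needed one has the ester 1,3-diaxial to C20, so the ring substituents work against it. The enolate is fully substituted, so the aldol cannot be corrected by equilibration without retro-aldol cleavage. A3 already contains C5 and the quaternary C10 and needs its own stereocontrolled synthesis. As in A2, ring B of A4 still lacks C17, C11 and the side chain, and the ester must later be reduced.
- Comparison: the chosen route fixes C4 by a stereospecific inversion at an epoxide carbon, not by a transition-state preference, and it delivers ring B fully functionalised.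

**Alternative 3: carbonylative lactonisation as the central step.**
- Disconnection: C13–C16 and C16–O15. In the forward direction Pd(PPh3)4 and CO convert the (Z)-iodide A5 into the protected target A6.
- For it: the reaction is reliable and mild, its regiochemistry is fixed by the position of iodine and by ring size, and it tolerates C8=C17 and silyl ethers. On reliability it is stronger than the chosen key step.
- Against it: it forms no ring of the carbon skeleton and no stereocentre. A5 already contains the complete decalin with six stereocentres, so a plan centred on this step leaves the real problems (C4, the ring fusion, the alkene position, C11) unanswered.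
- Comparison: the chosen route keeps this reaction as step 23 and puts the strategic weight on the step that builds the core.

Key step: step 15

## Route

Remark on intermediates: salts that arise from a numbered compound by deprotonation alone (alkoxides, enolates, the dianion of 14, the lithium acetylide of 26) are not numbered separately.

Remark on compounds 3 and 4: they are racemic at the oxygen-bearing CH carbon, which becomes the aldehyde carbon of 5.

Step 1
Reactants: 1 geraniol, (2E)-3,7-dimethylocta-2,6-dien-1-ol
Product: 2 tert-butyl{[(2E)-3,7-dimethylocta-2,6-dien-1-yl]oxy}diphenylsilane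
Conditions: t-BuPh2SiCl, imidazole, DMF, 0 °C to rt
Reagents that add atoms: tert-butyl(chloro)diphenylsilane, CC(C)(C)[Si](Cl)(c1ccccc1)c1ccccc1
Why: Silyl ether formation at a primary alcohol. The TBDPS group is chosen because it has to pass periodic acid, iBu2AlH, the titanium–tartrate epoxidation and NaH/BnBr and then leave with fluoride beside an epoxide.

Step 2
Reactants: 2 tert-butyl{[(2E)-3,7-dimethylocta-2,6-dien-1-yl]oxy}diphenylsilane
Product: 3 tert-butyl{[(2E)-5-(3,3-dimethyloxiran-2-yl)-3-methylpent-2-en-1-yl]oxy}diphenylsilane (racemic)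
Conditions: mCPBA (1 equiv), NaHCO3, CH2Cl2, −20 to 0 °C
Reagents that add atoms: 3-chloroperoxybenzoic acid, OOC(=O)c1cccc(Cl)c1
Why: Prilezhaev epoxidation; the distal trisubstituted alkene is the more electron-rich one because the proximal alkene is deactivated by the allylic oxygen. The stereocentre formed is destroyed in step 3, so it needs no control.

Step 3
Reactants: 3 tert-butyl{[(2E)-5-(3,3-dimethyloxiran-2-yl)-3-methylpent-2-en-1-yl]oxy}diphenylsilane
Product: 5 (4E)-6-[(tert-butyldiphenylsilyl)oxy]-4-methylhex-4-enal, via vicinal diol 4 (not isolated)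
Conditions: H5IO6, THF/H2O, 0 °C
Reagents that add atoms: none
Why: Acid-catalysed hydration of the epoxide at its tertiary carbon and periodate glycol cleavage in one pot, with loss of acetone. The remaining trisubstituted alkene and the TBDPS ether are inert to periodic acid at 0 °C.

Step 4
Reactants: 5 (4E)-6-[(tert-butyldiphenylsilyl)oxy]-4-methylhex-4-enal; 6 ethyl 2-[bis(2,2,2-trifluoroethoxy)phosphoryl]propanoate
Product: 7 ethyl (2Z,6E)-8-[(tert-butyldiphenylsilyl)oxy]-2,6-dimethylocta-2,6-dienoate
Conditions: 6, KN(SiMe3)2, 18-crown-6, THF, −78 °C; then 5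
Reagents that add atoms: none
Why: Still–Gennari olefination; the electron-poor phosphonate and the dissociated potassium ion make elimination from the kinetic adduct fast, so the (Z)-enoate should form. This geometry places the future C19 cis to the chain.

Step 5
Reactants: 7 ethyl (2Z,6E)-8-[(tert-butyldiphenylsilyl)oxy]-2,6-dimethylocta-2,6-dienoate
Product: 8 (2Z,6E)-8-[(tert-butyldiphenylsilyl)oxy]-2,6-dimethylocta-2,6-dien-1-ol
Conditions: iBu2AlH, CH2Cl2, −78 °C
Reagents that add atoms: none
Why: 1,2-Reduction of a conjugated ester to the allylic alcohol; the alkene geometry is not touched at −78 °C.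

Step 6
Reactants: 8 (2Z,6E)-8-[(tert-butyldiphenylsilyl)oxy]-2,6-dimethylocta-2,6-dien-1-ol
Product: 9 [(2S,3R)-3-{(3E)-5-[(tert-butyldiphenylsilyl)oxy]-3-methylpent-3-en-1-yl}-2-methyloxiran-2-yl]methanol
Conditions: Ti(OiPr)4 (10 mol%), L-(+)-diethyl tartrate (12 mol%), t-BuOOH, 4 Å MS, CH2Cl2, −20 °C
Reagents that add atoms: tert-butyl hydroperoxide, CC(C)(C)OO
Why: Sharpless asymmetric epoxidation, which acts only on the alkene of the free allylic alcohol. L-(+)-tartrate delivers oxygen to the face that makes the hydroxymethyl-bearing carbon (2S), which with the (Z)-alkene gives the (2S,3R) epoxide, i.e. C4 (S) and C3 (R). This is the only step that brings absolute configuration into the route.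

Step 7
Reactants: 9 [(2S,3R)-3-{(3E)-5-[(tert-butyldiphenylsilyl)oxy]-3-methylpent-3-en-1-yl}-2-methyloxiran-2-yl]methanol
Product: 10 tert-butyl({(2E)-5-[(2R,3S)-3-[(benzyloxy)methyl]-3-methyloxiran-2-yl]-3-methylpent-2-en-1-yl}oxy)diphenylsilane
Conditions: NaH, BnBr, Bu4NI (cat.), THF, 0 °C to rt
Reagents that add atoms: benzyl bromide, BrCc1ccccc1
Why: Williamson etherification of the primary alkoxide; in dry THF benzylation is faster than Payne rearrangement of the epoxy alkoxide. The benzyl ether is stable to all later steps up to the cyclisation and can chelate the Lewis acid there.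

Step 8
Reactants: 10 tert-butyl({(2E)-5-[(2R,3S)-3-[(benzyloxy)methyl]-3-methyloxiran-2-yl]-3-methylpent-2-en-1-yl}oxy)diphenylsilane
Product: 11 (2E)-5-[(2R,3S)-3-[(benzyloxy)methyl]-3-methyloxiran-2-yl]-3-methylpent-2-en-1-ol
Conditions: Bu4NF, THF, 0 °C to rt
Reagents that add atoms: none
Why: Fluoride cleavage of the silyl ether; the trisubstituted epoxide and the benzyl ether do not react with fluoride.

Step 9
Reactants: 11 (2E)-5-[(2R,3S)-3-[(benzyloxy)methyl]-3-methyloxiran-2-yl]-3-methylpent-2-en-1-ol
Product: 13 (2S,3R)-2-[(benzyloxy)methyl]-3-[(3E)-5-bromo-3-methylpent-3-en-1-yl]-2-methyloxirane, via allylic mesylate 12 (not isolated)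
Conditions: MsCl, Et3N, CH2Cl2, −40 °C; then LiBr, THF, 0 °C
Reagents that add atoms: lithium bromide, [Li+].[Br-]
Why: Mesylation and SN2 displacement by bromide. The low temperature and the absence of protic acid keep the epoxide closed and the primary allylic position untransposed.

Step 10
Reactants: 13 (2S,3R)-2-[(benzyloxy)methyl]-3-[(3E)-5-bromo-3-methylpent-3-en-1-yl]-2-methyloxirane; 14 methyl acetoacetate
Product: 15 methyl (6E)-9-[(2R,3S)-3-[(benzyloxy)methyl]-3-methyloxiran-2-yl]-7-methyl-3-oxonon-6-enoate
Conditions: 14, NaH, THF, 0 °C; n-BuLi, 0 °C; then 13, 0 °C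
Reagents that add atoms: none
Why: γ-Alkylation of the acetoacetate dianion: the more basic terminal carbanion attacks the allylic bromide by SN2 and forms C6–C7. A hindered trisubstituted epoxide does not compete with an allylic bromide at 0 °C.

Step 11
Reactants: 15 methyl (6E)-9-[(2R,3S)-3-[(benzyloxy)methyl]-3-methyloxiran-2-yl]-7-methyl-3-oxonon-6-enoate
Product: 16 methyl (2Z,6E)-9-[(2R,3S)-3-[(benzyloxy)methyl]-3-methyloxiran-2-yl]-3-[(diethoxyphosphoryl)oxy]-7-methylnona-2,6-dienoate
Conditions: NaH, Et2O, 0 °C; then ClP(O)(OEt)2
Reagents that add atoms: diethyl chlorophosphate, CCOP(=O)(Cl)OCC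
Why: O-Phosphorylation of the chelated sodium enolate in ether, which should give the (Z)-enol phosphate with the phosphate cis to the ester.

Step 12
Reactants: 16 methyl (2Z,6E)-9-[(2R,3S)-3-[(benzyloxy)methyl]-3-methyloxiran-2-yl]-3-[(diethoxyphosphoryl)oxy]-7-methylnona-2,6-dienoate; 17 (trimethylsilyl)methylmagnesium chloride
Product: 18 methyl (2Z,6E)-9-[(2R,3S)-3-[(benzyloxy)methyl]-3-methyloxiran-2-yl]-7-methyl-3-[(trimethylsilyl)methyl]nona-2,6-dienoate
Conditions: 17, Ni(acac)2 (5 mol%), THF, 0 °C to rt
Reagents that add atoms: none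
Why: Nickel-catalysed Kumada-type coupling of an enol phosphate with retention of geometry, the established way from β-keto esters to 3-(silylmethyl)alk-2-enoates; C17 ends cis to C11. A bis(silylmethyl)cuprate is not used because Me3SiCH2 is a poorly transferred ligand on copper. The Grignard reagent does not add to the conjugated ester at this temperature.

Step 13
Reactants: 18 methyl (2Z,6E)-9-[(2R,3S)-3-[(benzyloxy)methyl]-3-methyloxiran-2-yl]-7-methyl-3-[(trimethylsilyl)methyl]nona-2,6-dienoate
Product: 19 (2Z,6E)-9-[(2R,3S)-3-[(benzyloxy)methyl]-3-methyloxiran-2-yl]-7-methyl-3-[(trimethylsilyl)methyl]nona-2,6-dien-1-ol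
Conditions: iBu2AlH, CH2Cl2, −78 °C
Reagents that add atoms: none
Why: 1,2-Reduction of the conjugated ester; at −78 °C the ester is reduced much faster than a trisubstituted epoxide is opened.

Step 14
Reactants: 19 (2Z,6E)-9-[(2R,3S)-3-[(benzyloxy)methyl]-3-methyloxiran-2-yl]-7-methyl-3-[(trimethylsilyl)methyl]nona-2,6-dien-1-ol
Product: 20 (2Z,6E)-9-[(2R,3S)-3-[(benzyloxy)methyl]-3-methyloxiran-2-yl]-7-methyl-3-[(trimethylsilyl)methyl]nona-2,6-dien-1-yl acetate
Conditions: Ac2O, pyridine, DMAP (cat.), CH2Cl2, 0 °C
Reagents that add atoms: acetic anhydride, CC(=O)OC(C)=O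
Why: Acylation under basic conditions, which spares the acid-labile allylsilane and epoxide. The acetate keeps O11 from binding the aluminium reagent as an alkoxide.

Step 15
Reactants: 20 (2Z,6E)-9-[(2R,3S)-3-[(benzyloxy)methyl]-3-methyloxiran-2-yl]-7-methyl-3-[(trimethylsilyl)methyl]nona-2,6-dien-1-yl acetate
Product: 21 [(1R,4aS,5R,6R,8aR)-5-[(benzyloxy)methyl]-6-hydroxy-5,8a-dimethyl-2-methylidenedecahydronaphthalen-1-yl]methyl acetate (3R,4R,5S,9R,10R; 19-benzyloxy-3-hydroxy-8(17)-en-11-yl acetate)
Conditions: MeAlCl2 (2 equiv), CH2Cl2, −78 °C; Et3N/MeOH quench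
Reagents that add atoms: none
Why: MeAlCl2 binds the epoxide oxygen (and the neighbouring benzyl ether oxygen), the C4–O bond lengthens, and C5 of the C5=C10 alkene attacks C4 anti to the leaving oxygen; the tertiary C10 cation is taken by C9 of the allylsilane, and the β-silyl cation at C8 loses the Me3Si group to chloride to leave C8=C17. The closest known reaction type is the Lewis-acid-promoted bicyclisation of a trisubstituted epoxy polyene ended by an allylsilane, which gives exocyclic-methylene decalins. Ring A closes 6-endo-trig with respect to C5=C10, with both epoxide carbons in the ring (endo opening at the more substituted C4); ring B closes 6-endo-trig with respect to C8=C9. C4 is set by inversion at the epoxide carbon, so the CH2OBn group that is cis to the chain on the epoxide becomes the axial C19 and the methyl becomes the equatorial C18, while C3 keeps its configuration and its oxygen ends equatorial. C5 and C10 follow from anti addition across the (E)-C5=C10 alkene in a chair, which gives the trans fusion with H5 and C20 trans-diaxial. C9 follows from the chair of ring B and from the geometry of C8=C9, in which C11 is trans to C7 and so ends equatorial. The step needs opening at C4 and not C3 (secured by the tertiary centre and by chelation), chair–chair folding (secured by the all-trans backbone) and one alkene position (secured by silicon, since only the C17–Si bond is placed to be lost). The absolute sense of the whole array comes from the epoxide of step 6.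

Step 16
Reactants: 21 [(1R,4aS,5R,6R,8aR)-5-[(benzyloxy)methyl]-6-hydroxy-5,8a-dimethyl-2-methylidenedecahydronaphthalen-1-yl]methyl acetate
Product: 22 [(1R,4aS,5R,6R,8aR)-6-hydroxy-5-(hydroxymethyl)-5,8a-dimethyl-2-methylidenedecahydronaphthalen-1-yl]methanol (3,11,19-triol)
Conditions: Li, NH3(l)/THF, −78 °C; then NH4Cl
Reagents that add atoms: none
Why: Dissolving-metal reduction cleaves the benzyl ether to toluene and reduces the acetate to the alkoxide and ethanol; the isolated 1,1-disubstituted alkene is not reduced. The benzyl group is removed here because later neither hydrogenolysis (C8=C17, C13=C14) nor electron transfer (butenolide) could be used.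

Step 17
Reactants: 22 [(1R,4aS,5R,6R,8aR)-6-hydroxy-5-(hydroxymethyl)-5,8a-dimethyl-2-methylidenedecahydronaphthalen-1-yl]methanol
Product: 23 (3R,4R,5S,9R,10R)-3,19-O-isopropylidene-3,19-dihydroxy-12,13,14,15,16-pentanorlabd-8(17)-en-11-ol (22 with O3 and O19 joined in a 2,2-dimethyl-1,3-dioxane)
Conditions: Me2C(OMe)2, PPTS (cat.), CH2Cl2, rt
Reagents that add atoms: 2,2-dimethoxypropane, COC(C)(C)OC
Why: Thermodynamic acetalisation; only O3 and O19 can close a six-membered 1,3-dioxane, so the primary C11 hydroxyl stays free, and any mixed acyclic acetal on O11 falls apart on aqueous work-up.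

Step 18
Reactants: 23 (3R,4R,5S,9R,10R)-3,19-O-isopropylidene-3,19-dihydroxy-12,13,14,15,16-pentanorlabd-8(17)-en-11-ol
Product: 24 (3R,4R,5S,9R,10R)-3,19-O-isopropylidene-3,19-dihydroxy-12,13,14,15,16-pentanorlabd-8(17)-en-11-al
Conditions: Dess–Martin periodinane, NaHCO3, CH2Cl2, 0 °C
Reagents that add atoms: none
Why: Dess–Martin oxidation under buffered, non-basic conditions, chosen because this β,γ-unsaturated aldehyde can move its alkene into conjugation or epimerise at C9 with acid or base. The aldehyde is used at once; the equatorial formyl group is also the thermodynamic one.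

Step 19
Reactants: 24 (3R,4R,5S,9R,10R)-3,19-O-isopropylidene-3,19-dihydroxy-12,13,14,15,16-pentanorlabd-8(17)-en-11-al
Product: 25 (3R,4R,5S,9R,10R,11R)-3,19-O-isopropylidene-3,19-dihydroxy-15,16-dinorlabd-8(17)-en-13-yn-11-ol
Conditions: HC≡CCH2Br, Zn, THF, 0 °C; then 24, −78 to 0 °C
Reagents that add atoms: propargyl bromide, C#CCBr
Why: Barbier-type propargylation; allenylzinc bromide adds by SE2' through a six-membered transition state and gives the homopropargylic alcohol, and it is too weakly basic to enolise the aldehyde. C11 is set under Felkin–Anh control: the nucleophile comes anti to the quaternary C10 and past H9, with the carbonyl oxygen on the side of C8, which leads to the (11R) alcohol.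

Step 20
Reactants: 25 (3R,4R,5S,9R,10R,11R)-3,19-O-isopropylidene-3,19-dihydroxy-15,16-dinorlabd-8(17)-en-13-yn-11-ol
Product: 26 (3R,4R,5S,9R,10R,11R)-3,19-O-isopropylidene-11-(triethylsilyloxy)-15,16-dinorlabd-8(17)-en-13-yne-3,19-diol
Conditions: Et3SiOTf, 2,6-lutidine, CH2Cl2, −78 °C
Reagents that add atoms: triethylsilyl trifluoromethanesulfonate, CC[Si](CC)(CC)OS(=O)(=O)C(F)(F)F
Why: Silylation of a hindered secondary alcohol with the silyl triflate. O11 is masked so that only O15 directs the hydroalumination in step 22 and only O15 can close the lactone in step 23.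

Step 21
Reactants: 26 (3R,4R,5S,9R,10R,11R)-3,19-O-isopropylidene-11-(triethylsilyloxy)-15,16-dinorlabd-8(17)-en-13-yne-3,19-diol
Product: 27 (3R,4R,5S,9R,10R,11R)-3,19-O-isopropylidene-11-(triethylsilyloxy)-16-norlabd-8(17)-en-13-yne-3,15,19-triol (propargylic alcohol at C15)
Conditions: n-BuLi, THF, −78 °C; then (CH2O)n, −78 °C to rt
Reagents that add atoms: formaldehyde (from paraformaldehyde), C=O
Why: Deprotonation of the terminal alkyne and addition of the acetylide to formaldehyde install C15 as a propargylic alcohol; acetonide, silyl ether and alkene are inert to the base at −78 °C.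

Step 22
Reactants: 27 (3R,4R,5S,9R,10R,11R)-3,19-O-isopropylidene-11-(triethylsilyloxy)-16-norlabd-8(17)-en-13-yne-3,15,19-triol
Product: 29 (3R,4R,5S,9R,10R,11R,13Z)-13-iodo-3,19-O-isopropylidene-11-(triethylsilyloxy)-16-norlabda-8(17),13-diene-3,15,19-triol, via cyclic alkenylalanate 28 (not isolated)
Conditions: NaAlH2(OCH2CH2OMe)2, THF, 0 °C to rt; then I2, THF, −78 °C
Reagents that add atoms: iodine, II
Why: Hydroxyl-directed trans-hydroalumination; the O15 aluminate delivers hydride to C14 and leaves aluminium on C13 in a five-membered ring, and iodine replaces aluminium with retention. The (Z)-iodide therefore has iodine on C13 cis to the C15 hydroxymethyl group.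

Step 23
Reactants: 29 (3R,4R,5S,9R,10R,11R,13Z)-13-iodo-3,19-O-isopropylidene-11-(triethylsilyloxy)-16-norlabda-8(17),13-diene-3,15,19-triol
Product: 30 (3R,4R,5S,9R,10R,11R)-3,19-O-isopropylidene-11-(triethylsilyloxy)-3,19-dihydroxylabda-8(17),13-dien-16,15-olide
Conditions: Pd(PPh3)4 (10 mol%), CO (1 atm), Et3N, MeCN, 50 °C
Reagents that add atoms: carbon monoxide, [C-]#[O+]
Why: Carbonylative lactonisation; zerovalent palladium inserts into the C13–I bond, CO inserts, and the cis C15 hydroxyl captures the acylpalladium, forming C13–C16 and C16–O15. The C13=C14 alkene is already in its final place, so no isomerisation is needed.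

Step 24
Reactants: 30 (3R,4R,5S,9R,10R,11R)-3,19-O-isopropylidene-11-(triethylsilyloxy)-3,19-dihydroxylabda-8(17),13-dien-16,15-olide
Product: 31 14-deoxy-11-hydroxyandrographolide, 3-{(2R)-2-hydroxy-2-[(1R,4aS,5R,6R,8aR)-6-hydroxy-5-(hydroxymethyl)-5,8a-dimethyl-2-methylidenedecahydronaphthalen-1-yl]ethyl}furan-2(5H)-one
Conditions: 48% aq. HF/MeCN, 0 °C to rt
Reagents that add atoms: none
Why: HF cleaves the triethylsilyl ether and the aqueous acid hydrolyses the 1,3-dioxane. The conditions are mild and short enough to leave the exocyclic alkene and the butenolide unchanged.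

## Compound list

1 | geraniol, (2E)-3,7-dimethylocta-2,6-dien-1-ol | CC(C)=CCC/C(C)=C/CO | starting material
2 | tert-butyl{[(2E)-3,7-dimethylocta-2,6-dien-1-yl]oxy}diphenylsilane | CC(C)=CCC/C(C)=C/CO[Si](c1ccccc1)(c1ccccc1)C(C)(C)C | intermediate
3 | tert-butyl{[(2E)-5-(3,3-dimethyloxiran-2-yl)-3-methylpent-2-en-1-yl]oxy}diphenylsilane (racemic) | CC1(C)OC1CC/C(C)=C/CO[Si](c1ccccc1)(c1ccccc1)C(C)(C)C | intermediate
4 | (6E)-8-[(tert-butyldiphenylsilyl)oxy]-2,6-dimethyloct-6-ene-2,3-diol (racemic, not isolated) | CC(C)(O)C(O)CC/C(C)=C/CO[Si](c1ccccc1)(c1ccccc1)C(C)(C)C | intermediate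
5 | (4E)-6-[(tert-butyldiphenylsilyl)oxy]-4-methylhex-4-enal | O=CCC/C(C)=C/CO[Si](c1ccccc1)(c1ccccc1)C(C)(C)C | intermediate
6 | ethyl 2-[bis(2,2,2-trifluoroethoxy)phosphoryl]propanoate | CCOC(=O)C(C)P(=O)(OCC(F)(F)F)OCC(F)(F)F | starting material
7 | ethyl (2Z,6E)-8-[(tert-butyldiphenylsilyl)oxy]-2,6-dimethylocta-2,6-dienoate | CCOC(=O)/C(C)=C\CC/C(C)=C/CO[Si](c1ccccc1)(c1ccccc1)C(C)(C)C | intermediate
8 | (2Z,6E)-8-[(tert-butyldiphenylsilyl)oxy]-2,6-dimethylocta-2,6-dien-1-ol | OC/C(C)=C\CC/C(C)=C/CO[Si](c1ccccc1)(c1ccccc1)C(C)(C)C | intermediate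
9 | [(2S,3R)-3-{(3E)-5-[(tert-butyldiphenylsilyl)oxy]-3-methylpent-3-en-1-yl}-2-methyloxiran-2-yl]methanol | CC(C)(C)[Si](c1ccccc1)(c1ccccc1)OC/C=C(\C)CC[C@H]1O[C@@]1(C)CO | intermediate
10 | tert-butyl({(2E)-5-[(2R,3S)-3-[(benzyloxy)methyl]-3-methyloxiran-2-yl]-3-methylpent-2-en-1-yl}oxy)diphenylsilane | CC(C)(C)[Si](c1ccccc1)(c1ccccc1)OC/C=C(\C)CC[C@H]1O[C@@]1(C)COCc1ccccc1 | intermediate
11 | (2E)-5-[(2R,3S)-3-[(benzyloxy)methyl]-3-methyloxiran-2-yl]-3-methylpent-2-en-1-ol | OC/C=C(\C)CC[C@H]1O[C@@]1(C)COCc1ccccc1 | intermediate
12 | (2E)-5-[(2R,3S)-3-[(benzyloxy)methyl]-3-methyloxiran-2-yl]-3-methylpent-2-en-1-yl methanesulfonate (not isolated) | CS(=O)(=O)OC/C=C(\C)CC[C@H]1O[C@@]1(C)COCc1ccccc1 | intermediate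
13 | (2S,3R)-2-[(benzyloxy)methyl]-3-[(3E)-5-bromo-3-methylpent-3-en-1-yl]-2-methyloxirane | BrC/C=C(\C)CC[C@H]1O[C@@]1(C)COCc1ccccc1 | intermediate
14 | methyl acetoacetate | COC(=O)CC(C)=O | starting material
15 | methyl (6E)-9-[(2R,3S)-3-[(benzyloxy)methyl]-3-methyloxiran-2-yl]-7-methyl-3-oxonon-6-enoate | COC(=O)CC(=O)CC/C=C(\C)CC[C@H]1O[C@@]1(C)COCc1ccccc1 | intermediate
16 | methyl (2Z,6E)-9-[(2R,3S)-3-[(benzyloxy)methyl]-3-methyloxiran-2-yl]-3-[(diethoxyphosphoryl)oxy]-7-methylnona-2,6-dienoate | COC(=O)/C=C(\OP(=O)(OCC)OCC)CC/C=C(\C)CC[C@H]1O[C@@]1(C)COCc1ccccc1 | intermediate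
17 | (trimethylsilyl)methylmagnesium chloride | C[Si](C)(C)C[Mg]Cl | starting material
18 | methyl (2Z,6E)-9-[(2R,3S)-3-[(benzyloxy)methyl]-3-methyloxiran-2-yl]-7-methyl-3-[(trimethylsilyl)methyl]nona-2,6-dienoate | COC(=O)/C=C(\C[Si](C)(C)C)CC/C=C(\C)CC[C@H]1O[C@@]1(C)COCc1ccccc1 | intermediate
19 | (2Z,6E)-9-[(2R,3S)-3-[(benzyloxy)methyl]-3-methyloxiran-2-yl]-7-methyl-3-[(trimethylsilyl)methyl]nona-2,6-dien-1-ol | OC/C=C(\C[Si](C)(C)C)CC/C=C(\C)CC[C@H]1O[C@@]1(C)COCc1ccccc1 | intermediate
20 | (2Z,6E)-9-[(2R,3S)-3-[(benzyloxy)methyl]-3-methyloxiran-2-yl]-7-methyl-3-[(trimethylsilyl)methyl]nona-2,6-dien-1-yl acetate | CC(=O)OC/C=C(\C[Si](C)(C)C)CC/C=C(\C)CC[C@H]1O[C@@]1(C)COCc1ccccc1 | intermediate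
21 | [(1R,4aS,5R,6R,8aR)-5-[(benzyloxy)methyl]-6-hydroxy-5,8a-dimethyl-2-methylidenedecahydronaphthalen-1-yl]methyl acetate | C=C1CC[C@@H]2[C@](C)(COCc3ccccc3)[C@H](O)CC[C@@]2(C)[C@@H]1COC(C)=O | intermediate
22 | [(1R,4aS,5R,6R,8aR)-6-hydroxy-5-(hydroxymethyl)-5,8a-dimethyl-2-methylidenedecahydronaphthalen-1-yl]methanol | C=C1CC[C@@H]2[C@](C)(CO)[C@H](O)CC[C@@]2(C)[C@@H]1CO | intermediate
23 | (3R,4R,5S,9R,10R)-3,19-O-isopropylidene-3,19-dihydroxy-12,13,14,15,16-pentanorlabd-8(17)-en-11-ol | C=C1CC[C@@H]2[C@](C)(COC(C)(C)O3)[C@H]3CC[C@@]2(C)[C@@H]1CO | intermediate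
24 | (3R,4R,5S,9R,10R)-3,19-O-isopropylidene-3,19-dihydroxy-12,13,14,15,16-pentanorlabd-8(17)-en-11-al | C=C1CC[C@@H]2[C@](C)(COC(C)(C)O3)[C@H]3CC[C@@]2(C)[C@@H]1C=O | intermediate
25 | (3R,4R,5S,9R,10R,11R)-3,19-O-isopropylidene-3,19-dihydroxy-15,16-dinorlabd-8(17)-en-13-yn-11-ol | C=C1CC[C@@H]2[C@](C)(COC(C)(C)O3)[C@H]3CC[C@@]2(C)[C@@H]1[C@H](O)CC#C | intermediate
26 | 11-O-triethylsilyl ether of 25 | C=C1CC[C@@H]2[C@](C)(COC(C)(C)O3)[C@H]3CC[C@@]2(C)[C@@H]1[C@H](O[Si](CC)(CC)CC)CC#C | intermediate
27 | (3R,4R,5S,9R,10R,11R)-3,19-O-isopropylidene-11-(triethylsilyloxy)-16-norlabd-8(17)-en-13-yne-3,15,19-triol | C=C1CC[C@@H]2[C@](C)(COC(C)(C)O3)[C@H]3CC[C@@]2(C)[C@@H]1[C@H](O[Si](CC)(CC)CC)CC#CCO | intermediate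
28 | sodium alkenylalanate of 27 (Al on C13 and O15 in a five-membered ring, two 2-methoxyethoxy ligands; not isolated) | C=C1CC[C@@H]2[C@](C)(COC(C)(C)O3)[C@H]3CC[C@@]2(C)[C@@H]1[C@H](O[Si](CC)(CC)CC)CC1=CCO[Al-]1(OCCOC)OCCOC.[Na+] | intermediate
29 | (3R,4R,5S,9R,10R,11R,13Z)-13-iodo-3,19-O-isopropylidene-11-(triethylsilyloxy)-16-norlabda-8(17),13-diene-3,15,19-triol | C=C1CC[C@@H]2[C@](C)(COC(C)(C)O3)[C@H]3CC[C@@]2(C)[C@@H]1[C@H](O[Si](CC)(CC)CC)C/C(I)=C/CO | intermediate
30 | (3R,4R,5S,9R,10R,11R)-3,19-O-isopropylidene-11-(triethylsilyloxy)-3,19-dihydroxylabda-8(17),13-dien-16,15-olide | C=C1CC[C@@H]2[C@](C)(COC(C)(C)O3)[C@H]3CC[C@@]2(C)[C@@H]1[C@H](O[Si](CC)(CC)CC)CC1=CCOC1=O | intermediate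
31 | 14-deoxy-11-hydroxyandrographolide | C=C1CC[C@@H]2[C@](C)(CO)[C@H](O)CC[C@@]2(C)[C@@H]1[C@H](O)CC1=CCOC1=O | target

## Step count and least certain steps

Total step count: 24. Longest linear sequence: 24 steps (from geraniol 1; the route is linear, with 6, 14 and 17 entering as purchased reagents).

**Step 15 (key step).**
- What may go wrong: the CH2OBn group on C4 withdraws electron density from the carbon that must carry the positive charge. The activated epoxide may therefore rearrange by hydride shift, or open only as far as ring A with proton loss from C10, before ring B closes. The allylsilane may be protodesilylated by adventitious HCl, or the allylic acetate ionised by the Lewis acid. A boat fold of ring B would give the C9 epimer.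
- Fallback: it sets out from 15 and returns at 22, and it keeps the stereospecific epoxide opening but changes the terminating group to the β-keto ester. SnCl4 in CH2Cl2 at −78 °C should close both rings through the enol carbon C9 and give the bicyclic β-keto ester F1 (C8 ketone, equatorial ester on C9 after equilibration). Wittig methylenation with Ph3P=CH2 in hot toluene gives the methylidene ester F2. LiAlH4 reduces the ester to the 19-benzyloxy-3,11-diol F3, and Li in liquid NH3 removes the benzyl group to give 22.

**Step 12.**
- What may go wrong: opening or rearrangement of the trisubstituted epoxide by the Grignard reagent and its magnesium chloride during the hours the nickel coupling needs, or partial loss of the (Z)-geometry.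
- Fallback: it sets out from 15 and returns at 18. NaH and PhNTf2 convert 15 into the (Z)-enol triflate F4. Negishi coupling of F4 with Me3SiCH2ZnCl (from 17 and ZnCl2) under Pd(PPh3)4 catalysis at 0 °C gives 18 with a zinc reagent that does not attack epoxides.

**Step 19.**
- What may go wrong: poor or reversed facial selectivity at C11, because the inner hydrogen of the C17 methylene lies close to the Felkin–Anh trajectory; also SE2 addition to give the allenyl carbinol, and migration of C8=C17 into conjugation before addition.
- Fallback: it sets out from 24 and returns at 25. If the propargylation gives mainly the (11S) alcohol F5, this is separated and inverted by Mitsunobu reaction (4-nitrobenzoic acid, PPh3, diisopropyl azodicarboxylate) to the (11R) 4-nitrobenzoate F6, and K2CO3 in MeOH releases 25.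

**Step 22.**
- What may go wrong: incomplete or wrongly directed hydroalumination (hydride to C13), reduction past the alkenyl stage to the allylic alcohol without iodine, loss of the silyl ether, or addition of iodine to C8=C17.
- Fallback: it sets out from 27 and returns at 30, leaving out 29. Palladium-catalysed cyclocarbonylation of the alkynol (Pd2(dba)3, 1,4-bis(diphenylphosphino)butane, CO/H2, CH2Cl2, 95 °C) closes the 2(5H)-furanone directly; ring size allows the carbonyl carbon only on C13.

## Further compounds

F1 | step 15 | methyl (3R,4R,5S,9S,10R)-19-(benzyloxy)-3-hydroxy-8-oxo-12,13,14,15,16,17-hexanorlabdan-11-oate | O=C1CC[C@@H]2[C@](C)(COCc3ccccc3)[C@H](O)CC[C@@]2(C)[C@@H]1C(=O)OC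
F2 | step 15 | methyl (3R,4R,5S,9R,10R)-19-(benzyloxy)-3-hydroxy-12,13,14,15,16-pentanorlabd-8(17)-en-11-oate | C=C1CC[C@@H]2[C@](C)(COCc3ccccc3)[C@H](O)CC[C@@]2(C)[C@@H]1C(=O)OC
F3 | step 15 | (3R,4R,5S,9R,10R)-19-(benzyloxy)-12,13,14,15,16-pentanorlabd-8(17)-ene-3,11-diol | C=C1CC[C@@H]2[C@](C)(COCc3ccccc3)[C@H](O)CC[C@@]2(C)[C@@H]1CO
F4 | step 12 | methyl (2Z,6E)-9-[(2R,3S)-3-[(benzyloxy)methyl]-3-methyloxiran-2-yl]-7-methyl-3-{[(trifluoromethyl)sulfonyl]oxy}nona-2,6-dienoate | COC(=O)/C=C(\OS(=O)(=O)C(F)(F)F)CC/C=C(\C)CC[C@H]1O[C@@]1(C)COCc1ccccc1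
F5 | step 19 | (3R,4R,5S,9R,10R,11S)-3,19-O-isopropylidene-3,19-dihydroxy-15,16-dinorlabd-8(17)-en-13-yn-11-ol | C=C1CC[C@@H]2[C@](C)(COC(C)(C)O3)[C@H]3CC[C@@]2(C)[C@@H]1[C@@H](O)CC#C
F6 | step 19 | (3R,4R,5S,9R,10R,11R)-3,19-O-isopropylidene-3,19-dihydroxy-15,16-dinorlabd-8(17)-en-13-yn-11-yl 4-nitrobenzoate | C=C1CC[C@@H]2[C@](C)(COC(C)(C)O3)[C@H]3CC[C@@]2(C)[C@@H]1[C@H](OC(=O)c4ccc(cc4)[N+](=O)[O-])CC#C
F0 | step 22 | none | none
A1 | alternative 1 | (bromomethyl)dimethylsilyl ether of the 4-methyl-4(5)-octalin-3-ol with C20 on C10 and a 1,3-dioxolane at C9 | C1CCC2=C(C)[C@H](O[Si](C)(C)CBr)CC[C@@]2(C)C13OCCO3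
A2 | alternative 1 | trans-decalin with a dimethyl-oxasilolane bridging O3 and C19 and a 1,3-dioxolane at C9 | C1CC[C@@H]2[C@]3(C)C[Si](C)(C)O[C@@H]3CC[C@@]2(C)C14OCCO4
A3 | alternative 2 | ring-B cyclohexane (C9 dioxolane) with the 3-oxopropyl chain C1–C3 and C20 on C10 and the tertiary α-bromo ester C4 unit on C5 | C1CC[C@H](C(C)(Br)C(=O)OC)[C@@](C)(CCC=O)C12OCCO2
A4 | alternative 2 | trans-decalin β-hydroxy ester, 3-hydroxy with methyl and axial methoxycarbonyl (C19) on C4 and a 1,3-dioxolane at C9 | C1CC[C@@H]2[C@](C)(C(=O)OC)[C@H](O)CC[C@@]2(C)C13OCCO3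
A5 | alternative 3 | (13Z)-13-iodo-15-ol with 3,19-acetonide and 11-O-tert-butyldimethylsilyl ether | C=C1CC[C@@H]2[C@](C)(COC(C)(C)O3)[C@H]3CC[C@@]2(C)[C@@H]1[C@H](O[Si](C)(C)C(C)(C)C)C/C(I)=C/CO
A6 | alternative 3 | 3,19-acetonide 11-O-tert-butyldimethylsilyl ether of 31 | C=C1CC[C@@H]2[C@](C)(COC(C)(C)O3)[C@H]3CC[C@@]2(C)[C@@H]1[C@H](O[Si](C)(C)C(C)(C)C)CC1=CCOC1=O
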